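**Plan**

1. Target: (5S)-1-(4-hydroxy-3-methoxyphenyl)-3-oxotetradecan-5-yl acetate (C1 = ArCH2, C3 = ketone, C5 = CH–OAc, C6–C14 = nonyl).
2. Retrosynthesis: remove an O-benzyl group from the phenol; mask the C3 ketone as C2 of a 1,3-dithiane; cut C3–C4 to give a 2-(2-arylethyl)-1,3-dithiane, (S)-2-nonyloxirane and Ac2O; cut C6–C7 of the oxirane back to (S)-epichlorohydrin and an octyl Grignard reagent.
3. Enabling feature: the 1,3-relationship between the C3 carbonyl carbon and the C5 oxygen. C4H2–C5H–O is an opened oxirane and C3 is an acyl carbon, so both are natural acceptors; they are joined after polarity reversal of C3 inside the six-membered S–C–S ring.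
4. Forward: dihydroconiferyl alcohol → benzyl ether → aldehyde → dithiane; (S)-epichlorohydrin → chlorohydrin → epoxide; one-flask union at C3–C4 with acetylation of the C5 alkoxide; thioacetal hydrolysis; hydrogenolysis. The arene is the only ring of the target and is bought.
5. Stereochemistry: the single stereocentre C5 (S) comes from (S)-epichlorohydrin; no bond to C5 is broken afterwards.

Key step: step 6

Assumption: C5 of the given SMILES is (S) by CIP analysis (O > CH2C(=O) > nonyl > H); dihydroconiferyl alcohol, (S)-epichlorohydrin and n-octylmagnesium bromide are taken as commercial.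

**Route**

Step 1
Reactants: 1 dihydroconiferyl alcohol [3-(4-hydroxy-3-methoxyphenyl)propan-1-ol]; 2 benzyl bromide
Product: 3 3-[4-(benzyloxy)-3-methoxyphenyl]propan-1-ol
Conditions: K2CO3, acetone, reflux
Reagents that add atoms: benzyl bromide, BrCc1ccccc1
Why: Williamson ether synthesis; K2CO3 deprotonates only the phenol, so benzylation should be chemoselective over the primary alcohol.

Step 2
Reactants: 3 3-[4-(benzyloxy)-3-methoxyphenyl]propan-1-ol
Product: 4 3-[4-(benzyloxy)-3-methoxyphenyl]propanal
Conditions: TEMPO (10 mol%), PhI(OAc)2, CH2Cl2, rt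
Reagents that add atoms: none
Why: TEMPO/oxoammonium oxidation of a primary alcohol should stop at the aldehyde under anhydrous conditions and tolerates the benzyl and methyl aryl ethers.

Step 3
Reactants: 4 3-[4-(benzyloxy)-3-methoxyphenyl]propanal; 5 propane-1,3-dithiol
Product: 6 2-{2-[4-(benzyloxy)-3-methoxyphenyl]ethyl}-1,3-dithiane
Conditions: BF3·OEt2 (cat.), CH2Cl2, 0 °C
Reagents that add atoms: propane-1,3-dithiol, SCCCS
Why: Lewis-acid-catalysed dithioacetalisation of an unhindered aliphatic aldehyde is fast at 0 °C, so the aryl benzyl ether should survive the brief exposure; it installs the S–C–S ring that later acidifies the C3–H.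

Step 4
Reactants: 7 (S)-epichlorohydrin [(2S)-2-(chloromethyl)oxirane]; 8 n-octylmagnesium bromide
Product: 9 (2S)-1-chloroundecan-2-ol
Conditions: CuI (10 mol%), THF, −40 → −20 °C; then H2O
Reagents that add atoms: n-octylmagnesium bromide, CCCCCCCC[Mg]Br
Why: Copper-catalysed Grignard opening of an epihalohydrin proceeds by SN2 at the unsubstituted oxirane carbon, leaving the C–Cl bond and the stereocentre untouched, so the (S) configuration should be carried over.

Step 5
Reactants: 9 (2S)-1-chloroundecan-2-ol
Product: 10 (S)-2-nonyloxirane [(S)-1,2-epoxyundecane]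
Conditions: NaOH (powdered), Et2O, rt
Reagents that add atoms: none
Why: Intramolecular Williamson (3-exo-tet) displacement of chloride by the alkoxide; the stereocentre carries the nucleophilic oxygen and is not the site of substitution, so the (S)-epoxide should result.

Step 6
Reactants: 6 2-{2-[4-(benzyloxy)-3-methoxyphenyl]ethyl}-1,3-dithiane; 10 (S)-2-nonyloxirane; 11 acetic anhydride
Product: 14 (2S)-1-{2-[2-(4-benzyloxy-3-methoxyphenyl)ethyl]-1,3-dithian-2-yl}undecan-2-yl acetate, via lithiated dithiane 12 (not isolated), via lithium alkoxide 13 (not isolated)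
Conditions: n-BuLi, THF, −30 °C; then 10 (1.2 equiv), −30 → 0 °C; then Ac2O, 0 °C → rt
Reagents that add atoms: acetic anhydride, CC(=O)OC(C)=O
Why: n-BuLi removes the C2–H of the 1,3-dithiane ring of 6 to give carbanion 12, stabilised by the two sulfur atoms, so the future C3 carbonyl carbon reacts as an acyl anion (Corey–Seebach umpolung). Carbanion 12 opens the monosubstituted oxirane 10 by SN2 at its CH2 terminus, which forms the C3–C4 bond and releases the C5 lithium alkoxide 13, and Ac2O acylates this alkoxide in the same flask. The closest known reaction type is the alkylation of 2-alkyl-2-lithio-1,3-dithianes with terminal epoxides followed by O-acylation of the resulting alkoxide. No ring is closed and no new stereocentre is formed: the C5–O bond of (S)-10 is never broken, so C5 should be (S) by retention. The step needs attack at the oxirane CH2 and not at CH, which the steric demand of the tertiary carbanion toward a monosubstituted epoxide secures, and metalation at dithiane C2 and not at the benzylic OCH2 or the arene, which the acidity of the S,S-acetal C–H at −30 °C without a chelating amine secures. Acetylating while C3 is still a thioacetal closes the E1cB path by which a β-acetoxy ketone would lose acetic acid.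

Step 7
Reactants: 14 (2S)-1-{2-[2-(4-benzyloxy-3-methoxyphenyl)ethyl]-1,3-dithian-2-yl}undecan-2-yl acetate
Product: 15 (5S)-1-[4-(benzyloxy)-3-methoxyphenyl]-3-oxotetradecan-5-yl acetate
Conditions: MeI, CaCO3, MeCN/H2O (9:1), 45 °C
Reagents that add atoms: water, O
Why: Alkylative thioacetal hydrolysis; S-methylation turns each sulfur into a leaving group, water captures the thionium ions, and the CaCO3 buffer keeps the medium near neutral so that the acetate and benzyl ether should survive and β-elimination stay suppressed.

Step 8
Reactants: 15 (5S)-1-[4-(benzyloxy)-3-methoxyphenyl]-3-oxotetradecan-5-yl acetate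
Product: 16 (5S)-1-(4-hydroxy-3-methoxyphenyl)-3-oxotetradecan-5-yl acetate
Conditions: H2 (1 atm), 10% Pd/C, EtOAc, rt
Reagents that add atoms: none
Why: Catalytic hydrogenolysis of the aryl benzyl ether under neutral conditions should leave the aliphatic ketone, the non-benzylic acetate and C5 untouched; the sulfur has been removed before this step.

**Compound list**

1 | dihydroconiferyl alcohol, 3-(4-hydroxy-3-methoxyphenyl)propan-1-ol | OCCCc1ccc(O)c(OC)c1 | starting material
2 | benzyl bromide | BrCc1ccccc1 | starting material
3 | 3-[4-(benzyloxy)-3-methoxyphenyl]propan-1-ol | OCCCc1ccc(OCc2ccccc2)c(OC)c1 | intermediate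
4 | 3-[4-(benzyloxy)-3-methoxyphenyl]propanal | O=CCCc1ccc(OCc2ccccc2)c(OC)c1 | intermediate
5 | propane-1,3-dithiol | SCCCS | starting material
6 | 2-{2-[4-(benzyloxy)-3-methoxyphenyl]ethyl}-1,3-dithiane | C1CSC(CCc2ccc(OCc3ccccc3)c(OC)c2)SC1 | intermediate
7 | (S)-epichlorohydrin, (2S)-2-(chloromethyl)oxirane | ClC[C@@H]1CO1 | starting material
8 | n-octylmagnesium bromide | CCCCCCCC[Mg]Br | starting material
9 | (2S)-1-chloroundecan-2-ol | ClC[C@@H](O)CCCCCCCCC | intermediate
10 | (S)-2-nonyloxirane, (S)-1,2-epoxyundecane | CCCCCCCCC[C@@H]1OC1 | intermediate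
11 | acetic anhydride | CC(=O)OC(C)=O | starting material
12 | lithiated dithiane, 2-{2-[4-(benzyloxy)-3-methoxyphenyl]ethyl}-2-lithio-1,3-dithiane | [Li]C1(CCc2ccc(OCc3ccccc3)c(OC)c2)SCCCS1 | intermediate
13 | lithium alkoxide, lithium (2S)-1-{2-[2-(4-benzyloxy-3-methoxyphenyl)ethyl]-1,3-dithian-2-yl}undecan-2-olate | CCCCCCCCC[C@@H](CC1(CCc2ccc(OCc3ccccc3)c(OC)c2)SCCCS1)O[Li] | intermediate
14 | (2S)-1-{2-[2-(4-benzyloxy-3-methoxyphenyl)ethyl]-1,3-dithian-2-yl}undecan-2-yl acetate | CCCCCCCCC[C@@H](CC1(CCc2ccc(OCc3ccccc3)c(OC)c2)SCCCS1)OC(C)=O | intermediate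
15 | (5S)-1-[4-(benzyloxy)-3-methoxyphenyl]-3-oxotetradecan-5-yl acetate | CCCCCCCCC[C@@H](CC(=O)CCc1ccc(OCc2ccccc2)c(OC)c1)OC(C)=O | intermediate
16 | (5S)-1-(4-hydroxy-3-methoxyphenyl)-3-oxotetradecan-5-yl acetate | CCCCCCCCC[C@@H](CC(=O)CCc1ccc(O)c(OC)c1)OC(C)=O | target

**Step count and risks**

Total step count: 8. Longest linear sequence: 6 steps (steps 1, 2, 3, 6, 7, 8).

Steps most likely to fail:

Step 6 (key step). The metalation may be incomplete or go to the wrong site (the benzylic OCH2 or a ring position next to an ether), and the tertiary carbanion may open the epoxide only slowly; acetic anhydride would then acylate leftover carbanion. The fallback reverses the polarity assignment so that C4 becomes the donor and C3 stays an acceptor. It sets out from 4 and 9 and comes back to the route at 15. Aldehyde 4 would be oxidised (NaClO2, NaH2PO4, 2-methylbut-2-ene, t-BuOH/H2O) to 3-[4-(benzyloxy)-3-methoxyphenyl]propanoic acid F1 and condensed (EDC, MeNHOMe·HCl, Et3N) to 3-[4-(benzyloxy)-3-methoxyphenyl]-N-methoxy-N-methylpropanamide F2. Chlorohydrin 9 would be deprotonated with n-BuLi and reductively lithiated with lithium naphthalenide at −78 °C to lithium (2R)-1-lithioundecan-2-olate F3, a β-oxido organolithium in which the O–Li group is too poor a leaving group for β-elimination at this temperature. Addition of F3 to F2 should give the chelated tetrahedral adduct F4, which on aqueous work-up should collapse to (5S)-1-[4-(benzyloxy)-3-methoxyphenyl]-5-hydroxytetradecan-3-one F5. Acetylation (Ac2O, pyridine, 0 °C) would then give 15.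

Step 7. The ketone may lose acetic acid by β-elimination as it is unmasked, or S-alkylation may stall so that hydrolysis stays incomplete. The fallback inverts the order of acylation and unmasking, so that the thioacetal is opened on a substrate with no leaving group β to the new carbonyl. It sets out from 6 and 10 and comes back at 15. Step 6 would be run with an aqueous quench in place of Ac2O, so that alkoxide 13 is protonated to (2S)-1-{2-[2-(4-benzyloxy-3-methoxyphenyl)ethyl]-1,3-dithian-2-yl}undecan-2-ol F6. Hydrolysis of F6 (MeI, CaCO3, MeCN/H2O) should give the hydroxy ketone F5 already described for step 6, and acetylation (Ac2O, pyridine, 0 °C) would give 15.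

Step 4. Enantiopurity may erode through attack at the chloromethyl carbon or through halide-induced opening and re-closure of the oxirane, and the Grignard reagent may homocouple. The fallback replaces the copper-mediated alkylation by a Lewis-acid-mediated alkynylation that acts only at the activated oxirane at low temperature. It sets out from 7 and comes back at 9. Lithium oct-1-ynide (from oct-1-yne and n-BuLi) with BF3·OEt2 in THF at −78 °C should open 7 at the oxirane CH2 to give (2S)-1-chloroundec-4-yn-2-ol F7. Hydrogenation of the triple bond (H2, PtO2, EtOAc) would give 9.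

**Further compounds**

F1 | step 6 | 3-[4-(benzyloxy)-3-methoxyphenyl]propanoic acid | OC(=O)CCc1ccc(OCc2ccccc2)c(OC)c1
F2 | step 6 | 3-[4-(benzyloxy)-3-methoxyphenyl]-N-methoxy-N-methylpropanamide | CON(C)C(=O)CCc1ccc(OCc2ccccc2)c(OC)c1
F3 | step 6 | lithium (2R)-1-lithioundecan-2-olate | [Li]C[C@@H](O[Li])CCCCCCCCC
F4 | step 6 | chelated tetrahedral adduct, dilithium salt of (5S)-1-[4-(benzyloxy)-3-methoxyphenyl]-3-[methoxy(methyl)amino]tetradecane-3,5-diol | CCCCCCCCC[C@@H](CC(O[Li])(CCc1ccc(OCc2ccccc2)c(OC)c1)N(C)OC)O[Li]
F5 | step 6 | (5S)-1-[4-(benzyloxy)-3-methoxyphenyl]-5-hydroxytetradecan-3-one | CCCCCCCCC[C@@H](CC(=O)CCc1ccc(OCc2ccccc2)c(OC)c1)O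
F6 | step 7 | (2S)-1-{2-[2-(4-benzyloxy-3-methoxyphenyl)ethyl]-1,3-dithian-2-yl}undecan-2-ol | CCCCCCCCC[C@@H](CC1(CCc2ccc(OCc3ccccc3)c(OC)c2)SCCCS1)O
F7 | step 4 | (2S)-1-chloroundec-4-yn-2-ol | ClC[C@@H](O)CC#CCCCCCC
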